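## Retrosynthetic overview

1. Quinone 14 ⇐ 2,5-dimethoxyphenyl furan 13 by oxidative demethylation; the quinone is unmasked last.
2. 13 ⇐ furan ester 9 + 2-bromo-1,4-dimethoxybenzene by C5–H borylation and Suzuki coupling (aryl–furyl bond).
3. 9 ⇐ racemic carbinol 4 + mixed isovaleric carbonate 7 by an enantioconvergent O-acylation: the key C–O bond, which sets the (R) centre and installs the isovalerate together.
4. 4 ⇐ furan-3-carbaldehyde + prenyl chloride by α-selective prenylation.
5. Rings: none is built. The furan is bought, and the carbocycle comes from the bromoarene and becomes the quinone in the final step.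

Assumption: the target centre is (R) (O > furyl > CH2 > H). (R)-BTM is taken to acylate the (R)-carbinol faster, as it does with 1-aryl alkanols; if the sense proves opposite on this furyl carbinol, (S)-BTM is used with nothing else changed.

## Route

Step 1
Reactants: 1 furan-3-carbaldehyde; 2 1-chloro-3-methylbut-2-ene (prenyl chloride)
Product: 4 rac-1-(furan-3-yl)-4-methylpent-3-en-1-ol, via prenylbarium chloride 3 (not isolated)
Conditions: Ba* (BaI2, 2 equiv lithium biphenylide, THF, rt); 2, THF, −78 °C, 30 min; then 1, −78 °C, 30 min; H2O quench
Reagents that add atoms: none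
Why: Allylic barium reagents add to aldehydes at their unsubstituted α-carbon (α-selective carbonyl allylation), so the linear prenyl carbinol forms in preference to the γ (reverse-prenyl) adduct; the racemate is what step 3 needs.

Step 2
Reactants: 5 3-methylbutanoic acid (isovaleric acid); 6 isopropyl chloroformate
Product: 7 3-methylbutanoic propan-2-yl carbonic anhydride (isopropyl isovaleryl carbonate)
Conditions: Et3N (1.05 equiv), Et2O, 0 °C, 1 h; filter, concentrate, use crude
Reagents that add atoms: none
Why: Standard mixed carboxylic–carbonic anhydride formation, in which the triethylammonium carboxylate displaces chloride from the chloroformate.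

Step 3
Reactants: 4 rac-1-(furan-3-yl)-4-methylpent-3-en-1-ol; 7 isopropyl isovaleryl carbonate
Product: 9 (1R)-1-(furan-3-yl)-4-methylpent-3-en-1-yl 3-methylbutanoate, via ruthenium-bound ketone 8 (not isolated)
Conditions: (η5-C5Ph5)Ru(CO)2Cl (4 mol%), KOtBu (5 mol%), (R)-BTM (5 mol%), 7 (1.5 equiv), toluene/t-amyl alcohol 1:1, rt, 24–48 h
Reagents that add atoms: none
Why: Proposed new method: the chiral isothiourea (R)-BTM is acylated by 7 to an N-isovaleryl isothiouronium ion that stacks on the furan π-face (cation–π) and transfers the acyl group to the (R)-carbinol much faster than to the (S)-carbinol, while the Ru alkoxide formed with KOtBu racemises the unreacted alcohol by reversible β-hydride elimination to Ru-bound ketone 8 and re-insertion, and the isopropyl carbonate leaving group collapses to CO2 and isopropoxide so that no carboxylic acid quenches the Ru alkoxide, giving the (R)-ester from the whole racemate through C–O bond formation; the closest known reaction types are lipase/Ru dynamic kinetic resolution of secondary alcohols, the non-enzymatic version with a planar-chiral DMAP and an acetyl carbonate, and isothiourea kinetic resolution of aryl carbinols with anhydrides, none of which has been shown for an isothiourea/Ru pair, a branched acyl carbonate or a 3-furyl homoallylic carbinol.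

Step 4
Reactants: 9 (1R)-1-(furan-3-yl)-4-methylpent-3-en-1-yl 3-methylbutanoate; 10 bis(pinacolato)diboron; 11 2-bromo-1,4-dimethoxybenzene
Product: 13 (1R)-1-[5-(2,5-dimethoxyphenyl)furan-3-yl]-4-methylpent-3-en-1-yl 3-methylbutanoate, via furyl pinacol boronate 12 (not isolated)
Conditions: [Ir(cod)OMe]2 (1.5 mol%), dtbpy (3 mol%), 10 (1.0 equiv), MTBE, rt, 3 h; evaporate; then 11 (1.1 equiv), XPhos Pd G3 (2 mol%), 0.5 M aq K3PO4, THF, 40 °C, 2 h
Reagents that add atoms: none
Why: Iridium-catalysed C–H borylation is sterically controlled and takes the furan α-C–H remote from the branched 3-substituent (C5, since C2 is shielded), and the fast-activating Suzuki–Miyaura catalyst couples the 2-furyl boronate at 40 °C before protodeboronation; the ester, the trisubstituted alkene and the stereocentre are not touched under these neutral to mildly basic conditions.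

Step 5
Reactants: 13 (1R)-1-[5-(2,5-dimethoxyphenyl)furan-3-yl]-4-methylpent-3-en-1-yl 3-methylbutanoate
Product: 14 (1R)-1-[5-(3,6-dioxocyclohexa-1,4-dien-1-yl)furan-3-yl]-4-methylpent-3-en-1-yl 3-methylbutanoate (CNP0219765.1)
Conditions: CAN (2.5 equiv), MeCN/H2O 3:1, 0 °C, 10 min
Reagents that add atoms: water, O
Why: Oxidative demethylation of a hydroquinone dimethyl ether with ceric ammonium nitrate: single-electron oxidation of the dimethoxyarene, ipso attack of water and loss of methanol give the p-quinone within minutes at 0 °C, conditions under which the ester and the prenyl alkene survive and the stereocentre is not involved.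

## Compound list

1 | furan-3-carbaldehyde | O=Cc1ccoc1 | starting material
2 | 1-chloro-3-methylbut-2-ene (prenyl chloride) | CC(C)=CCCl | starting material
3 | (3-methylbut-2-en-1-yl)barium chloride (prenylbarium chloride, formed in the flask) | CC(C)=CC[Ba]Cl | intermediate
4 | rac-1-(furan-3-yl)-4-methylpent-3-en-1-ol | CC(C)=CCC(O)c1ccoc1 | intermediate
5 | 3-methylbutanoic acid (isovaleric acid) | CC(C)CC(=O)O | starting material
6 | isopropyl chloroformate (propan-2-yl carbonochloridate) | CC(C)OC(=O)Cl | starting material
7 | 3-methylbutanoic propan-2-yl carbonic anhydride (isopropyl isovaleryl carbonate) | CC(C)CC(=O)OC(=O)OC(C)C | intermediate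
8 | 1-(furan-3-yl)-4-methylpent-3-en-1-one (Ru-bound in step 3, not isolated) | CC(C)=CCC(=O)c1ccoc1 | intermediate
9 | (1R)-1-(furan-3-yl)-4-methylpent-3-en-1-yl 3-methylbutanoate | CC(C)=CC[C@@H](OC(=O)CC(C)C)c1ccoc1 | intermediate
10 | bis(pinacolato)diboron | CC1(C)OB(OC1(C)C)B1OC(C)(C)C(C)(C)O1 | starting material
11 | 2-bromo-1,4-dimethoxybenzene | COc1ccc(OC)c(Br)c1 | starting material
12 | (1R)-4-methyl-1-[5-(4,4,5,5-tetramethyl-1,3,2-dioxaborolan-2-yl)furan-3-yl]pent-3-en-1-yl 3-methylbutanoate (not isolated) | CC(C)=CC[C@@H](OC(=O)CC(C)C)c1coc(B2OC(C)(C)C(C)(C)O2)c1 | intermediate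
13 | (1R)-1-[5-(2,5-dimethoxyphenyl)furan-3-yl]-4-methylpent-3-en-1-yl 3-methylbutanoate | CC(C)=CC[C@@H](OC(=O)CC(C)C)c1coc(-c2cc(OC)ccc2OC)c1 | intermediate
14 | (1R)-1-[5-(3,6-dioxocyclohexa-1,4-dien-1-yl)furan-3-yl]-4-methylpent-3-en-1-yl 3-methylbutanoate | CC(C)=CC[C@@H](OC(=O)CC(C)C)c1coc(C2=CC(=O)C=CC2=O)c1 | target

## Step count and risks

Total step count: 5. Longest linear sequence: 4 (steps 1, 3, 4, 5); step 2 is a one-step side branch.

Three steps most likely to fail:

Step 3 (proposed new method). The isothiouronium may discriminate the two enantiomers poorly on a 3-furyl carbinol, or the Ru alkoxide may be acylated and the racemisation stall. The fallback uses known chemistry, sets out from 4 and comes back at 9. Alcohol 4 is oxidised with Dess–Martin periodinane (NaHCO3, CH2Cl2, 0 °C) to ketone 8, now isolated. Ketone 8 is reduced with (S)-2-methyl-CBS-oxazaborolidine (20 mol%) and catecholborane (toluene, −78 °C, which leaves the alkene alone) to (1R)-1-(furan-3-yl)-4-methylpent-3-en-1-ol F2, the aryl-type furyl group acting as the large substituent. F2 is esterified with acid 5 (DCC, DMAP, CH2Cl2, 0 °C to rt), with retention because the C–O bond at the stereocentre is not broken, to give 9.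

Step 5. CAN may attack the electron-rich furan in competition with the dimethoxyarene, and the medium is acidic. The fallback sets out from boronate 12 (made as in the first stage of step 4) and comes back at 14. Boronate 12 is coupled with commercial 2-bromobenzene-1,4-diol (XPhos Pd G3, degassed aq K3PO4, THF, 40 °C, under argon, mildly acidic work-up) to give the free hydroquinone (1R)-1-[5-(2,5-dihydroxyphenyl)furan-3-yl]-4-methylpent-3-en-1-yl 3-methylbutanoate F3. F3 is oxidised with Ag2O (Et2O, Na2SO4, rt) to 14, a low-potential two-electron oxidation that leaves furan, alkene and ester alone.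

Step 1. Activated barium is demanding to prepare, and any loss of α-selectivity gives the reverse-prenyl isomer. The fallback sets out from 1 and comes back at 4. Aldehyde 1 is treated with allylmagnesium bromide (THF, −78 °C) to give rac-1-(furan-3-yl)but-3-en-1-ol F1. F1 undergoes cross-metathesis with excess 2-methylbut-2-ene (Grubbs second-generation catalyst 3 mol%, CH2Cl2, 40 °C) to give 4, so the trisubstituted alkene is made by metathesis and no regioselective allyl transfer is needed.

## Further compounds

F1 | step 1 | rac-1-(furan-3-yl)but-3-en-1-ol | C=CCC(O)c1ccoc1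
F2 | step 3 | (1R)-1-(furan-3-yl)-4-methylpent-3-en-1-ol | CC(C)=CC[C@@H](O)c1ccoc1
F3 | step 5 | (1R)-1-[5-(2,5-dihydroxyphenyl)furan-3-yl]-4-methylpent-3-en-1-yl 3-methylbutanoate | CC(C)=CC[C@@H](OC(=O)CC(C)C)c1coc(-c2cc(O)ccc2O)c1
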